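**Retrosynthetic overview**

1. Target 15 ⇐ O-demethylation ⇐ (E)-styryl group by vinylogous aldol condensation of benzaldehyde at the 6-methyl of ring B (the 2-pyranone) ⇐ methoxy-methyl-pyranone 12 carrying the finished ring A (the cyclohexene).
2. Isopropyl group ⇐ isopropenyl (selective hydrogenation) ⇐ trans-acetyl (epimerization, Wittig) ⇐ cis-formyl cycloadduct 7.
3. Ring A ⇐ enantioselective iminium-catalysed Diels–Alder reaction of 3-dienylpyranone 5 with acrolein. It forms the bond from the pyranone-bearing CH to the future isopropyl-bearing CH together with the CH2–CH2 bond. 5 ⇐ Suzuki–Miyaura coupling of bromopyranone 2 with dienylboronate 4.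
4. Enabling feature: ring A is a cyclohexene whose only C=C, the C(CH3)=CH unit, has the two new bonds starting at its two allylic carbons. The methyl on the alkene carbon and ring B on the allylic CH polarize the diene in the same sense. The isopropyl methine carbon sits where a dienophile carbonyl carbon arrives, so it can enter as an activating, epimerizable formyl group and be taken to the hydrocarbon level afterwards.
5. Ring order: ring B is bought (1), ring A is formed in step 4, the phenyl ring C arrives with benzaldehyde in step 9.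

Key step: step 4

Remark: the target is taken as the 4-hydroxy-2-pyranone tautomer drawn; compounds 1, 3, 6 and 13 and all reagents named are catalogue chemicals.

**Route**

Step 1
Reactants: 1 4-methoxy-6-methyl-2H-pyran-2-one
Product: 2 3-bromo-4-methoxy-6-methyl-2H-pyran-2-one
Conditions: NBS (1.05 equiv), MeCN, rt, dark
Reagents that add atoms: N-bromosuccinimide, O=C1CCC(=O)N1Br
Why: Electrophilic bromination of the vinylogous ester should occur at C3, the ring carbon that is both alpha to the lactone carbonyl and beta to the methoxy group and hence the most nucleophilic position.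

Step 2
Reactants: 3 2-methylbut-1-en-3-yne
Product: 4 4,4,5,5-tetramethyl-2-[(1E)-3-methylbuta-1,3-dien-1-yl]-1,3,2-dioxaborolane
Conditions: pinacolborane (1.05 equiv), Cp2Zr(H)Cl (5 mol%), Et3N (10 mol%), neat, 60 °C
Reagents that add atoms: pinacolborane, B1OC(C)(C)C(C)(C)O1
Why: Zirconium-hydride-catalysed hydroboration of a terminal alkyne is a syn, anti-Markovnikov addition that should leave the less reactive 1,1-disubstituted alkene untouched and give the (E)-dienylboronate.

Step 3
Reactants: 2 3-bromo-4-methoxy-6-methyl-2H-pyran-2-one; 4 4,4,5,5-tetramethyl-2-[(1E)-3-methylbuta-1,3-dien-1-yl]-1,3,2-dioxaborolane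
Product: 5 4-methoxy-6-methyl-3-[(1E)-3-methylbuta-1,3-dien-1-yl]-2H-pyran-2-one
Conditions: Pd(PPh3)4 (5 mol%), K2CO3 (2 equiv), 1,4-dioxane/H2O 5:1, 80 °C
Reagents that add atoms: none
Why: Suzuki–Miyaura coupling of a 3-bromo-2-pyranone with an alkenylboronate proceeds with retention of the (E)-alkene geometry and installs the complete diene at C3 of ring B.

Step 4
Reactants: 5 4-methoxy-6-methyl-3-[(1E)-3-methylbuta-1,3-dien-1-yl]-2H-pyran-2-one; 6 acrolein
Product: 7 (1R,2S)-2-(4-methoxy-6-methyl-2-oxo-2H-pyran-3-yl)-4-methylcyclohex-3-ene-1-carbaldehyde (cis)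
Conditions: (5S)-5-benzyl-2,2,3-trimethylimidazolidin-4-one hydrochloride (20 mol%), acrolein (3 equiv), MeCN/H2O 95:5, -10 °C to rt
Reagents that add atoms: none
Why: Acrolein condenses with the secondary-amine salt to an (E)-iminium ion, which undergoes a concerted, asynchronous [4+2] cycloaddition with the s-cis diene and is then hydrolysed to the aldehyde with release of the amine. The closest known reaction type is the iminium-catalysed enantioselective Diels–Alder reaction of acrolein with acyclic (E)-1-substituted 3-methylbuta-1,3-dienes. Ring A is closed by intermolecular cycloaddition, both sigma bonds being formed suprafacially on diene and dienophile in one event, with no chain cyclization involved. The formyl-bearing center is controlled by the catalyst, whose benzyl group shields one face of the iminium ion so that the diene adds to the Si face of the acrolein alpha-carbon and gives (R); the pyranone-bearing center, the one that persists to the target, is then fixed as (S) by the endo transition state, which places the formyl group cis to ring B. Three selectivities are needed: regiochemistry, secured because the 3-methyl group and the 1-pyranonyl group of the diene both make the CH2 terminus the nucleophilic end, so the carbonyl-bearing dienophile carbon bonds to the pyranone-bearing terminus; endo over exo, expected from secondary orbital overlap with the iminium ion and made safe by removing the exo-derived diastereomer in step 6; and enantiofacial selectivity, secured by the catalyst.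

Step 5
Reactants: 7 (1R,2S)-2-(4-methoxy-6-methyl-2-oxo-2H-pyran-3-yl)-4-methylcyclohex-3-ene-1-carbaldehyde
Product: 8 3-[(1S,6R)-6-(1-hydroxyethyl)-3-methylcyclohex-2-en-1-yl]-4-methoxy-6-methyl-2H-pyran-2-one (both carbinol epimers)
Conditions: MeMgBr (1.2 equiv), THF, -78 °C; aqueous work-up
Reagents that add atoms: methylmagnesium bromide, C[Mg]Br
Why: Grignard addition to the aldehyde at -78 °C should be much faster than attack on the vinylogous ester of ring B, and the new carbinol center is of no consequence because it is oxidized in step 6.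

Step 6
Reactants: 8 3-[(1S,6R)-6-(1-hydroxyethyl)-3-methylcyclohex-2-en-1-yl]-4-methoxy-6-methyl-2H-pyran-2-one
Product: 9 3-[(1S,6R)-6-acetyl-3-methylcyclohex-2-en-1-yl]-4-methoxy-6-methyl-2H-pyran-2-one (cis)
Conditions: Dess–Martin periodinane (1.3 equiv), CH2Cl2, 0 °C to rt; chromatography, cis-ketone fraction only
Reagents that add atoms: none
Why: Dess–Martin oxidation under neutral conditions should give the methyl ketone without epimerization, and chromatography at this configurationally robust stage should remove the minor trans ketone that stems from the exo cycloadduct and would belong to the enantiomeric series after epimerization.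

Step 7
Reactants: 9 3-[(1S,6R)-6-acetyl-3-methylcyclohex-2-en-1-yl]-4-methoxy-6-methyl-2H-pyran-2-one
Product: 11 4-methoxy-6-methyl-3-[(1S,6S)-3-methyl-6-(prop-1-en-2-yl)cyclohex-2-en-1-yl]-2H-pyran-2-one, via trans-methyl ketone 10 (not isolated)
Conditions: KOtBu (0.2 equiv), THF, 0 °C to rt; then Ph3PCH3Br/KOtBu (3 equiv each, premixed in THF), 0 °C to rt
Reagents that add atoms: methyltriphenylphosphonium bromide, C[P+](c1ccccc1)(c1ccccc1)c1ccccc1.[Br-]
Why: Catalytic base should equilibrate the ketone through its enolate to the diequatorial trans isomer (thermodynamic control at the acetyl-bearing carbon, the pyranone-bearing center being untouched), and Wittig methylenation then converts the acetyl group into isopropenyl.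

Step 8
Reactants: 11 4-methoxy-6-methyl-3-[(1S,6S)-3-methyl-6-(prop-1-en-2-yl)cyclohex-2-en-1-yl]-2H-pyran-2-one
Product: 12 4-methoxy-6-methyl-3-[(1R,6R)-3-methyl-6-(propan-2-yl)cyclohex-2-en-1-yl]-2H-pyran-2-one
Conditions: H2 (1 atm), RhCl(PPh3)3 (5 mol%), toluene/EtOH 1:1, rt
Reagents that add atoms: none
Why: Homogeneous hydrogenation with RhCl(PPh3)3 is selective for the unhindered 1,1-disubstituted alkene over the trisubstituted ring-A alkene and the double bonds of ring B; no stereocenter is created, and the descriptors change only because the priority order changes.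

Step 9
Reactants: 12 4-methoxy-6-methyl-3-[(1R,6R)-3-methyl-6-(propan-2-yl)cyclohex-2-en-1-yl]-2H-pyran-2-one; 13 benzaldehyde
Product: 14 4-methoxy-3-[(1R,6R)-3-methyl-6-(propan-2-yl)cyclohex-2-en-1-yl]-6-[(E)-2-phenylethenyl]-2H-pyran-2-one
Conditions: benzaldehyde (2 equiv), Mg(OMe)2 (3 equiv), MeOH, reflux
Reagents that add atoms: none
Why: In this vinylogous aldol condensation the 6-methyl group of a 4-methoxy-2-pyranone is deprotonated by Mg(OMe)2 and condenses with benzaldehyde, E1cB dehydration giving the conjugated (E)-styryl group under thermodynamic control, while methoxide exchange at C4 is degenerate.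

Step 10
Reactants: 14 4-methoxy-3-[(1R,6R)-3-methyl-6-(propan-2-yl)cyclohex-2-en-1-yl]-6-[(E)-2-phenylethenyl]-2H-pyran-2-one
Product: 15 4-hydroxy-3-[(1R,6R)-3-methyl-6-(propan-2-yl)cyclohex-2-en-1-yl]-6-[(E)-2-phenylethenyl]-2H-pyran-2-one
Conditions: LiI (5 equiv), DMF, 100 °C, argon, dark; then 0.5 M HCl, 0 °C, to pH 3
Reagents that add atoms: none
Why: SN2 demethylation of the vinylogous methyl ester by iodide (the pyranonate is a carboxylate-like leaving group) avoids the strong Brønsted or Lewis acids that could add the liberated hydroxyl across the ring-A alkene, and it leaves both stereocenters and the (E)-alkene untouched.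

**Compound list**

1 | 4-methoxy-6-methyl-2H-pyran-2-one | COc1cc(C)oc(=O)c1 | starting material
2 | 3-bromo-4-methoxy-6-methyl-2H-pyran-2-one | COc1cc(C)oc(=O)c1Br | intermediate
3 | 2-methylbut-1-en-3-yne | CC(=C)C#C | starting material
4 | 4,4,5,5-tetramethyl-2-[(1E)-3-methylbuta-1,3-dien-1-yl]-1,3,2-dioxaborolane | CC(=C)/C=C/B1OC(C)(C)C(C)(C)O1 | intermediate
5 | 4-methoxy-6-methyl-3-[(1E)-3-methylbuta-1,3-dien-1-yl]-2H-pyran-2-one | COc1cc(C)oc(=O)c1/C=C/C(C)=C | intermediate
6 | acrolein (prop-2-enal) | C=CC=O | starting material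
7 | (1R,2S)-2-(4-methoxy-6-methyl-2-oxo-2H-pyran-3-yl)-4-methylcyclohex-3-ene-1-carbaldehyde | CC1=C[C@H](c2c(OC)cc(C)oc2=O)[C@H](C=O)CC1 | intermediate
8 | 3-[(1S,6R)-6-(1-hydroxyethyl)-3-methylcyclohex-2-en-1-yl]-4-methoxy-6-methyl-2H-pyran-2-one | CC1=C[C@H](c2c(OC)cc(C)oc2=O)[C@H](C(C)O)CC1 | intermediate
9 | 3-[(1S,6R)-6-acetyl-3-methylcyclohex-2-en-1-yl]-4-methoxy-6-methyl-2H-pyran-2-one | CC1=C[C@H](c2c(OC)cc(C)oc2=O)[C@H](C(C)=O)CC1 | intermediate
10 | 3-[(1S,6S)-6-acetyl-3-methylcyclohex-2-en-1-yl]-4-methoxy-6-methyl-2H-pyran-2-one | CC1=C[C@H](c2c(OC)cc(C)oc2=O)[C@@H](C(C)=O)CC1 | intermediate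
11 | 4-methoxy-6-methyl-3-[(1S,6S)-3-methyl-6-(prop-1-en-2-yl)cyclohex-2-en-1-yl]-2H-pyran-2-one | CC1=C[C@H](c2c(OC)cc(C)oc2=O)[C@@H](C(C)=C)CC1 | intermediate
12 | 4-methoxy-6-methyl-3-[(1R,6R)-3-methyl-6-(propan-2-yl)cyclohex-2-en-1-yl]-2H-pyran-2-one | CC1=C[C@H](c2c(OC)cc(C)oc2=O)[C@@H](C(C)C)CC1 | intermediate
13 | benzaldehyde | O=Cc1ccccc1 | starting material
14 | 4-methoxy-3-[(1R,6R)-3-methyl-6-(propan-2-yl)cyclohex-2-en-1-yl]-6-[(E)-2-phenylethenyl]-2H-pyran-2-one | CC1=C[C@H](c2c(OC)cc(/C=C/c3ccccc3)oc2=O)[C@@H](C(C)C)CC1 | intermediate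
15 | 4-hydroxy-3-[(1R,6R)-3-methyl-6-(propan-2-yl)cyclohex-2-en-1-yl]-6-[(E)-2-phenylethenyl]-2H-pyran-2-one | CC1=C[C@H](c2c(O)cc(/C=C/c3ccccc3)oc2=O)[C@@H](C(C)C)CC1 | target

**Step count and risks**

Total steps: 10. Longest linear sequence: 9 (steps 1 and 3 to 10, from compound 1); step 2 is a one-step side branch.

Steps most likely to fail:

Step 4. The diene terminus is flanked by the carbonyl and methoxy groups of ring B, so cycloaddition with the bulky iminium ion may be slow. The acid co-catalyst may oligomerize the diene. The endo preference may erode, and the exo mode delivers the opposite configuration at the pyranone-bearing carbon. Fallback, from 5 back to 9, by auxiliary-controlled Lewis-acid Diels–Alder chemistry: (4S)-4-benzyl-1,3-oxazolidin-2-one is N-acylated (MeMgBr, THF, -78 °C, then acryloyl chloride) to (4S)-4-benzyl-3-(prop-2-enoyl)-1,3-oxazolidin-2-one F1. F1 and diene 5 with Et2AlCl (2.5 equiv, one equivalent being consumed by the pyranone carbonyl) in CH2Cl2 at -78 °C should give the endo cycloadduct (4S)-4-benzyl-3-{[(1R,2S)-2-(4-methoxy-6-methyl-2-oxo-2H-pyran-3-yl)-4-methylcyclohex-3-en-1-yl]carbonyl}-1,3-oxazolidin-2-one F2, the chelated s-cis acrylimide exposing the same Si face of the alpha-carbon. Transamidation of F2 with Me3Al/MeNH(OMe)·HCl (CH2Cl2, -15 °C to rt) gives (1R,2S)-N-methoxy-2-(4-methoxy-6-methyl-2-oxo-2H-pyran-3-yl)-N,4-dimethylcyclohex-3-ene-1-carboxamide F3 and returns the auxiliary. MeMgBr (THF, -20 °C) converts F3 into cis ketone 9.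

Step 7. The ylide may act as a base instead of a nucleophile, enolizing the hindered ketone and deprotonating the pyranone 6-methyl group, and the cis-to-trans equilibration may be incomplete before olefination. Fallback, from 9 back to 11, by a Peterson olefination through an isolated adduct: 9 is equilibrated with DBU (toluene, rt to 50 °C) and trans ketone 10 is now isolated. Addition of Me3SiCH2Li/CeCl3 (THF, -78 °C), a weakly basic organocerium reagent, gives the beta-hydroxysilane 3-[(1S,6S)-6-[2-hydroxy-1-(trimethylsilyl)propan-2-yl]-3-methylcyclohex-2-en-1-yl]-4-methoxy-6-methyl-2H-pyran-2-one F4 (either carbinol epimer serves). KOtBu (THF, rt) then effects syn-elimination to 11.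

Step 9. Deprotonation of the 6-methyl group of the 3-substituted pyranone may be sluggish under equilibrium conditions, the aldol step may revert, and methoxide may open the lactone on prolonged heating. Fallback, from 12 back to 14, by kinetic aldol addition followed by a separate elimination: LiN(SiMe3)2 (THF, -78 °C) and then benzaldehyde give the aldol adduct 6-(2-hydroxy-2-phenylethyl)-4-methoxy-3-[(1R,6R)-3-methyl-6-(propan-2-yl)cyclohex-2-en-1-yl]-2H-pyran-2-one F5. Mesylation (MsCl, Et3N, CH2Cl2, 0 °C) gives, without isolation, 2-{4-methoxy-5-[(1R,6R)-3-methyl-6-(propan-2-yl)cyclohex-2-en-1-yl]-6-oxo-6H-pyran-2-yl}-1-phenylethyl methanesulfonate F6, and E1cB elimination with DBU in the same flask gives (E)-alkene 14.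

**Further compounds**

F1 | step 4 | (4S)-4-benzyl-3-(prop-2-enoyl)-1,3-oxazolidin-2-one | C=CC(=O)N1[C@@H](Cc2ccccc2)COC1=O
F2 | step 4 | (4S)-4-benzyl-3-{[(1R,2S)-2-(4-methoxy-6-methyl-2-oxo-2H-pyran-3-yl)-4-methylcyclohex-3-en-1-yl]carbonyl}-1,3-oxazolidin-2-one | CC1=C[C@H](c2c(OC)cc(C)oc2=O)[C@H](C(=O)N2[C@@H](Cc3ccccc3)COC2=O)CC1
F3 | step 4 | (1R,2S)-N-methoxy-2-(4-methoxy-6-methyl-2-oxo-2H-pyran-3-yl)-N,4-dimethylcyclohex-3-ene-1-carboxamide | CC1=C[C@H](c2c(OC)cc(C)oc2=O)[C@H](C(=O)N(C)OC)CC1
F4 | step 7 | 3-[(1S,6S)-6-[2-hydroxy-1-(trimethylsilyl)propan-2-yl]-3-methylcyclohex-2-en-1-yl]-4-methoxy-6-methyl-2H-pyran-2-one | CC1=C[C@H](c2c(OC)cc(C)oc2=O)[C@@H](C(C)(O)C[Si](C)(C)C)CC1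
F5 | step 9 | 6-(2-hydroxy-2-phenylethyl)-4-methoxy-3-[(1R,6R)-3-methyl-6-(propan-2-yl)cyclohex-2-en-1-yl]-2H-pyran-2-one | CC1=C[C@H](c2c(OC)cc(CC(O)c3ccccc3)oc2=O)[C@@H](C(C)C)CC1
F6 | step 9 | 2-{4-methoxy-5-[(1R,6R)-3-methyl-6-(propan-2-yl)cyclohex-2-en-1-yl]-6-oxo-6H-pyran-2-yl}-1-phenylethyl methanesulfonate | CC1=C[C@H](c2c(OC)cc(CC(OS(C)(=O)=O)c3ccccc3)oc2=O)[C@@H](C(C)C)CC1
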